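Compare the north and south-east runs first: both hold 0.0910 M of incoming ligand, but north has half the leaving ligand.

| setting | south-east | east | north | flask |
|---|---|---|---|---|
| starting complex | 0.14 M | 0.14 M | 0.070 M | 0.14 M |
| incoming ligand | 0.65 equiv | 0.98 equiv | 1.3 equiv | 1.30 equiv |
| leaving ligand | 5 equiv | 5 equiv | 5 equiv | 5.00 equiv |
| scavenger | 0.50 equiv | 0.50 equiv | 0.50 equiv | 0.500 equiv |
| remark | run made earlier | run made earlier | run made earlier |  |
| time |  |  |  | 5.0 min |

| run | time / min | starting complex / % | complex with three exchanged / % |
|---|---|---|---|
| south-east | 0.250 | 98.8 | 0 |
| south-east | 0.417 | 97.0 | 0.4 |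
| south-east | 0.833 | 94.8 | 0 |
| south-east | 1.50 | 90.8 | 0 |
| south-east | 3.00 | 84.5 | 0.2 |
| east | 0.250 | 97.8 | 0 |
| east | 0.417 | 95.6 | 0.7 |
| east | 0.833 | 92.5 | 0.2 |
| east | 1.50 | 87.5 | 0.7 |
| east | 3.00 | 77.5 | 0.7 |
| north | 0.250 | 97.9 | 0.3 |
| north | 0.833 | 93.0 | 0.3 |
| north | 1.33 | 88.7 | 0.1 |
| north | 2.00 | 84.1 | 0.5 |
| north | 3.00 | 77.7 | 1.1 |

(standard deviation of a reading: 0.3 percentage points)

- the numbers in the tables scatter by 0.3 percentage points (one standard deviation)
- a reading or a percentage of leaving ligand counts all its forms, free or not
- the earlier runs do not show how much of incoming ligand is bound; that part of a forecast is a guess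

- part of the starting complex that has reacted at 5.0 min
- share of the unused incoming ligand that is free and not bound as idle adduct, at 5.0 min

Two chemists read that pair differently. The first takes the incoming ligand as free, so the pseudo-first-order loss of starting complex should not notice the leaving ligand, and the rate ratio of north to south-east should be 1. The second lets leaving ligand park incoming ligand as idle adduct. If the free part were a small remainder, it would vary inversely with c(leaving ligand), and the ratio would be 2.

These are the ends of the scale, and the logarithms of what remains at 3.00 min give 1.50, a reading that carries the scatter. Between the ends the ratio is (1 + b)/(1 + b/2), so south-east has 1.99 for b, the parking number, bound over free incoming ligand at a given c(leaving ligand).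

The flask has the same c(leaving ligand) as south-east, so I reckon its free share at 33.5 %. Scaling the south-east loss by ligand and time gives 43.0 % reacted in the flask, on the high side, since ligand is used meanwhile.

The forecast sides with the second chemist: 41 % reacted (37 % to 45 %) and 40 % free (15 % to 85 %), since “the partial inhibition could mean ligand is held by leaving ligand”. Its free share is higher than mine.

The flask gives 40.1 % reacted and 39.7 % free, inside both ranges.

    scavenger + leaving ligand → scavenged by-product (k = 0.160 /M/s)
    starting complex + incoming ligand → leaving ligand + complex with one exchanged (k = 0.0290 /M/s)
    complex with one exchanged → side product (k = 0.0250 /s)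
    incoming ligand → decomposition product (k = 2.10 × 10⁻⁵ /s)
    leaving ligand + incoming ligand ⇌ idle adduct, settled at all times (K = 2.40 /M)
    complex with one exchanged + incoming ligand → leaving ligand + complex with two exchanged (k = 0.0750 /M/s)
    complex with two exchanged + incoming ligand → leaving ligand + complex with three exchanged (k = 0.170 /M/s)

The flask's free share means a parking number of 1.52, against 1.99 read from the runs. Now take the neighbouring flask with 1.20 equiv of leaving ligand. At 5.00 min it shows 106 % of that charge, against 90.3 % of 5.00 equiv in the flask at the same moment, so the flask's 1.52 scales to 0.426 and the free share to 70.1 %. The first chemist's picture comes closer in that neighbouring flask: it holds 70.1 % free, more than the flask's 39.7 %, and 53.5 % of its starting complex has reacted.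

Readings and results come from a simulation for substances that don't exist; noise was put on by code.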